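The pyrrole ring is assembled from two open-chain pieces by cutting N1'–C5' and C2'–C3'. The key step exploits the fact that C3'(H)–C4'(Cl)–C5'(Cl) of the pyrrole is the carbon chain of 2,3,3-trichloroacrolein with both chlorines already in place, while C2' is the ketone α-carbon next to carbonyl C7 and N1' its amino substituent. One operation therefore joins an aryl aminomethyl ketone to the enal by chloride displacement and intramolecular aldol condensation, giving the 2-aroyl-4,5-dichloropyrrole without any chlorination of the electron-rich benzene ring. The precursor is 2-amino-1-[2,4-dimethoxy-3-(4-methylpentyl)phenyl]ethanone, kept as its hydrochloride and liberated only in the presence of the electrophile.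

Key step: step 4

Assumption: 2,3,3-trichloroacrolein is taken as a catalogue reagent and distilled before use; the target has no stereocentre, so no configuration has to be set.

Step 1
Reactants: 1 1,3-dimethoxybenzene; 2 1-bromo-4-methylpentane
Product: 4 1,3-dimethoxy-2-(4-methylpentyl)benzene, via 2,6-dimethoxyphenyllithium 3 (not isolated)
Conditions: n-BuLi (1.1 equiv), THF, 0 °C to rt; then 2 (1.2 equiv), 0 °C to 50 °C
Reagents that add atoms: none
Why: Directed ortho-metalation between the two methoxy groups should give the C2 aryllithium, which is alkylated by the unhindered primary bromide in an SN2 reaction.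

Step 2
Reactants: 4 1,3-dimethoxy-2-(4-methylpentyl)benzene; 5 chloroacetyl chloride
Product: 6 2-chloro-1-[2,4-dimethoxy-3-(4-methylpentyl)phenyl]ethanone
Conditions: AlCl3 (1.1 equiv), CH2Cl2, −10 to 0 °C; cold 1 M HCl quench
Reagents that add atoms: none
Why: Friedel–Crafts acylation should occur at C4, para to one methoxy group and ortho to the other, and the low temperature and short contact time should spare the flanked C2 methyl ether.

Step 3
Reactants: 6 2-chloro-1-[2,4-dimethoxy-3-(4-methylpentyl)phenyl]ethanone; 7 hexamethylenetetramine
Product: 9 2-amino-1-[2,4-dimethoxy-3-(4-methylpentyl)phenyl]ethanone hydrochloride, via hexaminium chloride 8 (not isolated)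
Conditions: 7 (1.1 equiv), NaI (0.1 equiv), CHCl3, 50 °C; solvent exchange; conc. HCl, EtOH, 40 °C
Reagents that add atoms: hydrogen chloride, Cl
Why: In this Delépine reaction the activated α-chloroketone should quaternise one nitrogen of 7 by SN2, and acid ethanolysis of the aminal cage then releases the primary amine directly as its stable hydrochloride, so neither an azide nor the self-condensing free α-aminoketone is handled.

Step 4
Reactants: 9 2-amino-1-[2,4-dimethoxy-3-(4-methylpentyl)phenyl]ethanone hydrochloride; 10 2,3,3-trichloroacrolein
Product: 13 (4,5-dichloro-1H-pyrrol-2-yl)[2,4-dimethoxy-3-(4-methylpentyl)phenyl]methanone, via free aminoketone 11 (not isolated), via chloroenaminal 12 (not isolated)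
Conditions: 10 (1.2 equiv), MeCN, −20 °C, DBU (2.0 equiv) added over 1 h; then DBU (1.5 equiv), −20 °C to rt
Reagents that add atoms: none
Why: Proposed new method: the amine 11, set free gradually from 9 while 10 is in excess, should add to the doubly chlorinated β-carbon of 10 and expel chloride (addition–elimination at a vinylic carbon, forming N1'–C5'), giving the push-pull enaminal 12, whose low C=C rotation barrier and N–H···O=C hydrogen bond place N1' and the formyl group cis. Further DBU then forms the enolate at C2' (α to the ketone carbon C7), which attacks the formyl carbon C3' in a 5-(enolexo)-exo-trig aldol closure (forming C2'–C3'), and loss of water aromatises the five-membered ring to the 2-aroyl-4,5-dichloropyrrole 13. The closest known reaction type is the base-mediated condensation of β-chloroenals or vinamidinium salts with glycine esters and α-amino ketones to pyrrole-2-carboxylates and 2-acylpyrroles, together with ring closures of N-(alkoxycarbonylmethyl) ketene N,S-acetals in which a methylthio leaving group stays on the nitrogen-bearing carbon; what is unproven is that the chlorine at C5' survives. No stereocentre is created, so no stereocontrol is required. The step needs nitrogen to attack the β-carbon and not the aldehyde, since an imine would end in the 3,4-dichloro isomer: the β,β-dichloroenal is a vinylogous acid chloride whose chloride loss is irreversible, whereas carbinolamine formation is reversible and imine dehydration slow under anhydrous conditions, and once 12 exists its formyl group is a deactivated vinylogous formamide. It also needs C- and not O-attack of the enolate and no second amination at C5': the formyl carbon is a far better electrophile than the nitrogen-donated C5', and the slow release of 11 into excess 10 keeps free amine scarce, which also suppresses dihydropyrazine formation.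

Step 5
Reactants: 13 (4,5-dichloro-1H-pyrrol-2-yl)[2,4-dimethoxy-3-(4-methylpentyl)phenyl]methanone
Product: 14 (4,5-dichloro-1H-pyrrol-2-yl)[2,4-dihydroxy-3-(4-methylpentyl)phenyl]methanone (CNP0317757.0)
Conditions: BBr3 (5 equiv), CH2Cl2, −78 °C to rt; then MeOH, H2O
Reagents that add atoms: none
Why: In this Lewis-acid ether cleavage BBr3 should coordinate each aryl methyl ether and bromide remove the methyl group by SN2, the C2 ether being helped by chelation to the ketone, while the diaryl ketone, both C–Cl bonds and the alkyl chain are inert and the excess reagent covers binding to the carbonyl and the pyrrole N–H.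

Compound list
1 | 1,3-dimethoxybenzene | COc1cccc(OC)c1 | starting material
2 | 1-bromo-4-methylpentane | CC(C)CCCBr | starting material
3 | 2,6-dimethoxyphenyllithium | [Li]c1c(OC)cccc1OC | intermediate
4 | 1,3-dimethoxy-2-(4-methylpentyl)benzene | CC(C)CCCc1c(OC)cccc1OC | intermediate
5 | chloroacetyl chloride | O=C(Cl)CCl | starting material
6 | 2-chloro-1-[2,4-dimethoxy-3-(4-methylpentyl)phenyl]ethanone | CC(C)CCCc1c(OC)ccc(C(=O)CCl)c1OC | intermediate
7 | hexamethylenetetramine | C1N2CN3CN1CN(C2)C3 | starting material
8 | 1-{2-[2,4-dimethoxy-3-(4-methylpentyl)phenyl]-2-oxoethyl}-1,3,5,7-tetraazaadamantan-1-ium chloride (hexaminium chloride) | CC(C)CCCc1c(OC)ccc(C(=O)C[N+]23CN4CN(CN(C4)C2)C3)c1OC.[Cl-] | intermediate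
9 | 2-amino-1-[2,4-dimethoxy-3-(4-methylpentyl)phenyl]ethanone hydrochloride | CC(C)CCCc1c(OC)ccc(C(=O)C[NH3+])c1OC.[Cl-] | intermediate
10 | 2,3,3-trichloroacrolein (2,3,3-trichloroprop-2-enal) | O=CC(Cl)=C(Cl)Cl | starting material
11 | 2-amino-1-[2,4-dimethoxy-3-(4-methylpentyl)phenyl]ethanone (free base) | CC(C)CCCc1c(OC)ccc(C(=O)CN)c1OC | intermediate
12 | (2Z)-2,3-dichloro-3-({2-[2,4-dimethoxy-3-(4-methylpentyl)phenyl]-2-oxoethyl}amino)prop-2-enal | CC(C)CCCc1c(OC)ccc(C(=O)CN/C(Cl)=C(Cl)\C=O)c1OC | intermediate
13 | (4,5-dichloro-1H-pyrrol-2-yl)[2,4-dimethoxy-3-(4-methylpentyl)phenyl]methanone | CC(C)CCCc1c(OC)ccc(C(=O)c2cc(Cl)c(Cl)[nH]2)c1OC | intermediate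
14 | (4,5-dichloro-1H-pyrrol-2-yl)[2,4-dihydroxy-3-(4-methylpentyl)phenyl]methanone | CC(C)CCCc1c(O)ccc(C(=O)c2cc(Cl)c(Cl)[nH]2)c1O | target

Total step count: 5
Longest linear sequence: 5 steps (1 to 4 to 6 to 9 to 13 to 14)

Steps most likely to fail

Step 4. The amine may condense at the aldehyde instead of displacing chloride, which would lead to the isomeric dichloropyrrole. The enaminal may also lose its C5' chlorine by hydrolysis, by a second amination or by oxazole closure through the enolate oxygen, and the liberated aminoketone may self-condense. The fallback uses known chemistry, sets out from 4 and comes back at 13. Purchased 4,5-dichloro-1H-pyrrole-2-carboxylic acid F1 would be converted with oxalyl chloride and catalytic DMF in CH2Cl2 into 4,5-dichloro-1H-pyrrole-2-carbonyl chloride F2. F2 would then acylate 4 under AlCl3 (2.2 equiv) in CH2Cl2 at 0 °C, a Friedel–Crafts acylation with the same C4 regiochemistry as step 2. Both chlorines are again brought in on the pyrrole piece, and steps 2 and 3 fall away.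

Step 2. The Lewis acid may cleave the flanked C2 methyl ether once the ketone is formed (the freed phenol would later close onto the chloromethyl ketone), or acylation may proceed twice. The fallback sets out from 4 and comes back at 6. Bromination with NBS in MeCN at 0 °C to rt, para to a methoxy group, would give 1-bromo-2,4-dimethoxy-3-(4-methylpentyl)benzene F3. Bromine–lithium exchange with n-BuLi in THF at −78 °C would give [2,4-dimethoxy-3-(4-methylpentyl)phenyl]lithium F4. F4 would be acylated in the same flask by 2-chloro-N-methoxy-N-methylacetamide, whose chelated tetrahedral adduct collapses only on aqueous HCl quench, delivering 6 without any Lewis acid.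

Step 5. Cleavage of the C4 methyl ether, which has no chelation assistance, may stall, or forcing the reaction may degrade the electron-rich resorcinol–pyrrole ketone in the acidic medium. The fallback sets out from 13 and comes back at 14. BCl3 in CH2Cl2 at −78 to 0 °C would remove only the ketone-chelated C2 methyl ether, giving (4,5-dichloro-1H-pyrrol-2-yl)[2-hydroxy-4-methoxy-3-(4-methylpentyl)phenyl]methanone F5. The remaining C4 ether would then be cleaved by SN2 attack of thiolate at the methyl group (NaSEt, DMF, 110 °C, acidic work-up). Under these basic conditions phenol and pyrrole are masked as their anions and no strong acid is present.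

Further compounds
F1 | step 4 | 4,5-dichloro-1H-pyrrole-2-carboxylic acid (purchased) | OC(=O)c1cc(Cl)c(Cl)[nH]1
F2 | step 4 | 4,5-dichloro-1H-pyrrole-2-carbonyl chloride | O=C(Cl)c1cc(Cl)c(Cl)[nH]1
F3 | step 2 | 1-bromo-2,4-dimethoxy-3-(4-methylpentyl)benzene | CC(C)CCCc1c(OC)ccc(Br)c1OC
F4 | step 2 | [2,4-dimethoxy-3-(4-methylpentyl)phenyl]lithium | [Li]c1ccc(OC)c(CCCC(C)C)c1OC
F5 | step 5 | (4,5-dichloro-1H-pyrrol-2-yl)[2-hydroxy-4-methoxy-3-(4-methylpentyl)phenyl]methanone | CC(C)CCCc1c(OC)ccc(C(=O)c2cc(Cl)c(Cl)[nH]2)c1O
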